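## Structural features

The target is the (E)-4-hydroxycinnamate (p-coumarate) ester of junenol, a eudesmane alcohol. It has two six-membered carbocycles, ring A (C1–C5, C10) and ring B (C5–C10), fused trans at C5–C10. C10 is quaternary and carries the angular methyl C14. C4 carries the exocyclic methylidene C15. Ring B carries the ester oxygen at C6 and the isopropyl group at C7. The four stereocentres are contiguous (C10–C5–C6–C7; 10R,5S,6S,7S). H5, H6 and H7 are alternately axial, so the fusion is trans and the C6 oxygen and the isopropyl group are both equatorial. The fragile parts are the C4=C15 alkene (migrates into the ring under acid), the phenolic cinnamate (sensitive to base and nucleophiles) and, on the way, any β-hydroxy ketone spanning C4–C5–C6 (retro-aldol, dehydration). The real difficulty is the absolute configuration of the all-carbon quaternary centre C10 next to three tertiary centres, and then the acylation of a C6 hydroxyl crowded by the C4 methylidene and the C7 isopropyl group. The key step uses the fact that C10 and C5 are the β- and α-carbons of a ring A cyclohexenone whose carbonyl carbon C4 is the latent methylidene carbon, while C6 can be an aldehyde carbon; ring B is then closed across C7=C8.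

## Logic of the disconnections

20 is traced to 19 by masking the phenol as a silyl ether, and 19 is cut at the C6–O acyl bond into 14 and 17. This is the only link between the terpene and the aryl part, so the base-sensitive phenolic cinnamate can enter last. The gain is that 14 holds all four stereocentres and 17 comes from 15 by silylation alone. The forward acylation must reach a hindered equatorial alcohol without acid, and the last fluoride step must leave the ester and C4=C15 alone.

14 is cut at C4=C15 to the C4 ketone of 12 (through 13), with the C6 oxygen silylated. The ketone is the group that makes C5 nucleophilic earlier in the route. The demand is a methylenation of a crowded, enolisable ketone that neither epimerises C5 nor opens the ketol; this is why the hydroxyl of 11 is capped as in 12.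

11 is traced to 10 by removing the hydrogens at C7 and C8. A C7=C8 alkene is what a metathesis closure leaves, and the neighbouring C6 hydroxyl can steer hydrogen to one face. The C7 stereocentre is thereby reduced to a consequence of C6. The forward step must add hydrogen syn to the hydroxyl.

10 is cut at C7=C8, which opens ring B to the two terminal alkenes of 9. The bicycle becomes a monocycle in which C10, C5 and C6 are already in place. The forward closure must engage a 1,1-disubstituted alkene, and it needs the two arms trans on ring A.

9 is cut at C10–C14 and at C5–C6 into 4, 7 and 6. These two bonds flank the enone β- and α-carbons, so a single conjugate addition with enolate trapping makes both. Three stereocentres and the quaternary carbon are reduced to an achiral enone, a methyl donor and an achiral enal. The forward step needs catalyst control at C10, attack at C5 anti to the allyl group and a closed aldol transition state for C6.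

4 is cut at the bond between the ring carbon and the allyl CH2 into 1 and 2, using the carbonyl transposition of a vinylogous ester. 6 is cut at its C=CH2 bond to 5 and a one-carbon aldehyde. Both go back to commercial materials in one step each. The forward steps must keep the allyl double bond of 4 out of conjugation and must deliver 6 free of polymer.

## Other disconnections considered

Alternative 1: The cut runs through C5–C10 and C1–C2 and opens both rings at once. The precursor is the acyclic triene A1, a (Z)-2-silyloxydiene (C2=C3–C4=C5) tethered through C6–C9 to a trisubstituted vinyl sulfone (C10=C1). On heating, A1 would undergo an intramolecular Diels–Alder reaction to the trans-fused silyl enol ether A2 with the sulfone at C1.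
- In its favour: two rings, the ring fusion and the quaternary centre form in one reagent-free step, and the C4 oxygen arrives as a masked ketone. On ring construction this is better than the chosen plan, whose key step closes no ring.
- Against it here: C6 and C7 must be set beforehand on an open chain, and the enol ether and vinyl sulfone need defined geometry. The absolute configuration is imported by the chain synthesis and not by a catalyst. Facial selectivity rests on the C6 silyloxy group alone, at a hindered dienophile that needs high temperature, where the silyloxydiene can suffer hydrogen or silyl shifts.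
- Comparison: after A2 there remain enol ether hydrolysis, desulfonylation, methylenation, deprotection and acylation, so the endgame is at best equal in length. The mechanism is a concerted pericyclic reaction under substrate control against a catalytic addition under ligand control. The linear synthesis of A1 is estimated to take more steps than the three that lead to 9.

Alternative 2: The cut runs through C1–C10 and C4–C5 and removes ring A as the diene A4, (E)-1-(tert-butyldimethylsilyloxy)buta-1,3-diene. Ring B remains as thymoquinone A3, which already carries the C10 methyl and the C7 isopropyl group. A chiral oxazaborolidinium Lewis acid bound at the C6 carbonyl would direct endo addition of A4 across the C5=C10 alkene to the cis-fused ene-dione A5.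
- In its favour: both components are simple, and one catalytic step forms ring A and the quaternary centre with a predictable sense of induction. In forming C10 catalytically it equals the chosen plan, and in closing a ring in the same step it is better.
- Against it here: A5 has the wrong oxidation level and ring fusion. The C9 carbonyl must be deleted, C7=C8 and the C6 carbonyl reduced with control of C6 and C7, and C5 epimerised to trans. The C4 allylic silyl ether and its C2=C3 alkene must also be converted to a C4 ketone. The Lewis acid must in addition distinguish the two quinone carbonyls and the two trisubstituted alkenes.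
- Comparison: the cycloaddition fixes only C10 permanently, whereas the chosen key step fixes C10, C5 and C6 at the final oxidation level. The redox corrections after A5 are estimated to outnumber the operations that follow 9.

Alternative 3: The cut runs through C6–C7 and C5–C10 and unravels the skeleton to (2E,6E)-farnesyl diphosphate A6. A class 1 sesquiterpene synthase of the eudesmanol type would ionise A6, close the ten-membered ring at C6–C7, shift a hydride and capture water at C6. It would then close C5–C10 across the ring with proton loss from C15, giving junenol A7, identical with 14.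
- In its favour: one enzymatic step would deliver both rings, all four stereocentres, the hydroxyl and the methylidene without protecting groups. In step economy and structural gain per step this is clearly better than the chosen plan, and the closing acylation would be the same (equal).
- Against it here: it depends on an enzyme with exactly this product specificity and absolute configuration, and such cyclases often give mixtures. A6 is costly unless made in an engineered host, and the work becomes fermentation and isolation, not a synthesis from commercial chemicals.
- Comparison: a cationic cascade steered by an active site offers no handle to correct a stereocentre, while the chosen plan does. For a laboratory route the chosen plan is retained; Alternative 3 would be the better choice for supply at scale once a suitable enzyme is in hand.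

Key step: step 3

Assumption: positions are numbered as in the eudesmane skeleton, and the phosphoramidite is specified by the face it must address (the Si face of C10 of 4), the matching antipode of the ligand being chosen accordingly.

## Route

Step 1
Reactants: 1 3-ethoxycyclohex-2-en-1-one; 2 allylmagnesium bromide
Product: 4 3-(prop-2-en-1-yl)cyclohex-2-en-1-one, via tertiary carbinol 3 (not isolated)
Conditions: 2 (1.2 equiv), THF, 0 °C; then 1 M aq. HCl, 0 °C, short contact
Reagents that add atoms: water, O
Why: Stork–Danheiser enone transposition: 1,2-addition of the Grignard reagent to the vinylogous ester gives 3, and acid hydrolysis of the enol ether with loss of water and ethanol gives the 3-substituted enone. Short, cold acid contact should keep the allyl double bond out of conjugation.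

Step 2
Reactants: 5 3-methylbutanal
Product: 6 3-methyl-2-methylidenebutanal (2-isopropylacrolein)
Conditions: 37% aq. CH2O, pyrrolidine (10 mol%), propanoic acid (10 mol%), i-PrOH, 45 °C; distilled
Reagents that add atoms: formaldehyde, C=O
Why: Mannich-type α-methylenation of an aldehyde: the enamine adds to the formaldehyde-derived iminium ion and the amine is lost by β-elimination. 6 is distilled and used fresh because it polymerises on standing.

Step 3
Reactants: 4 3-(prop-2-en-1-yl)cyclohex-2-en-1-one; 7 trimethylaluminium; 6 3-methyl-2-methylidenebutanal
Product: 9 (2S,3R)-2-[(1R)-1-hydroxy-3-methyl-2-methylidenebutyl]-3-methyl-3-(prop-2-en-1-yl)cyclohexan-1-one, via dimethylaluminium enolate 8 (not isolated)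
Conditions: copper thiophene-2-carboxylate (5 mol%, monovalent copper), homochiral O,O'-(2,2'-biphenyldiyl) N,N-bis(1-phenylethyl)phosphoramidite (10 mol%), 7 (1.2 equiv), Et2O, −30 °C; then 6 (2.0 equiv), −78 → −20 °C; aq. KNaC4H4O6 (potassium sodium tartrate), 0 °C
Reagents that add atoms: none
Why: Transmetallation from 7 gives a ligand-bound methylcopper species that forms a π-complex with 4, adds at C10 to a trivalent copper intermediate and reductively eliminates the C10–C14 bond, leaving the regiodefined dimethylaluminium enolate 8 (C4–O–Al, C4=C5), which deprotonation of the saturated ketone would not give. The closest known reaction type is the copper-catalysed asymmetric conjugate addition of trialkylaluminium reagents to 3-substituted cyclohexenones with aldehyde trapping of the aluminium enolate (tandem conjugate addition–aldol). No ring is closed in this step; the two terminal alkenes are carried for the later closure of ring B. C10 is set by the phosphoramidite, whose antipode is chosen so that methyl is delivered to the Si face of C10 (priorities C5 > allyl CH2 > C1), which gives (R). C5 is set by the substrate: the aldehyde should add axially to the half-chair enolate on the face anti to the larger allyl group, so that the new C5–C6 bond is cis to methyl and trans to C9. C6 is set by the closed six-membered Zimmerman–Traxler chair of the ring-locked E(O)-enolate, with aluminium bridging both oxygens and the substituted vinyl group of 6 equatorial, which gives the anti aldol, here (1R) at the carbinol. The step needs 1,2- over 1,4-addition to the enal and aldol over methyl transfer to 6: the hard aluminium enolate and the α-branch of 6 favour carbonyl attack, while a small excess of 7, an excess of 6 and a cold quench should limit methyl transfer and retro-aldol.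

Step 4
Reactants: 9 (2S,3R)-2-[(1R)-1-hydroxy-3-methyl-2-methylidenebutyl]-3-methyl-3-(prop-2-en-1-yl)cyclohexan-1-one
Product: 10 (4aR,8R,8aS)-8-hydroxy-4a-methyl-7-(propan-2-yl)-3,4,4a,5,8,8a-hexahydronaphthalen-1(2H)-one
Conditions: second-generation Grubbs catalyst RuCl2(=CHPh)(H2IMes)(PCy3) (5 mol%), CH2Cl2 (0.01 M), 40 °C
Reagents that add atoms: none
Why: Ring-closing metathesis: the ruthenium carbene loads at the monosubstituted allyl alkene and closes the six-membered ring onto the 1,1-disubstituted alkene with loss of ethene. The trans arrangement of the two arms on ring A becomes the trans ring fusion, the free allylic hydroxyl is tolerated, and no stereocentre is created.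

Step 5
Reactants: 10 (4aR,8R,8aS)-8-hydroxy-4a-methyl-7-(propan-2-yl)-3,4,4a,5,8,8a-hexahydronaphthalen-1(2H)-one
Product: 11 (4aR,7S,8S,8aS)-8-hydroxy-4a-methyl-7-(propan-2-yl)octahydronaphthalen-1(2H)-one
Conditions: [Ir(cod)(PCy3)(py)]PF6 (5 mol%), H2 (1 atm), CH2Cl2, 0 °C → rt
Reagents that add atoms: none
Why: Hydroxyl-directed hydrogenation: the cationic iridium complex binds the C6 hydroxyl and delivers hydrogen to the α face of C7=C8, syn to oxygen, so H7 is cis to O6 and the isopropyl group becomes equatorial (7S). The same face is remote from the axial C14 methyl, so steric and directing effects agree.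

Step 6
Reactants: 11 (4aR,7S,8S,8aS)-8-hydroxy-4a-methyl-7-(propan-2-yl)octahydronaphthalen-1(2H)-one
Product: 12 (4aR,7S,8S,8aS)-4a-methyl-7-(propan-2-yl)-8-[(triethylsilyl)oxy]octahydronaphthalen-1(2H)-one
Conditions: TESCl, imidazole, DMAP (cat.), DMF, rt
Reagents that add atoms: chlorotriethylsilane, CC[Si](Cl)(CC)CC
Why: Silyl ether formation at the secondary alcohol under mild base leaves the ketone untouched. The cap prevents alkoxide formation, and hence retro-aldol opening of ring B, under the ylide conditions of step 7.

Step 7
Reactants: 12 (4aR,7S,8S,8aS)-4a-methyl-7-(propan-2-yl)-8-[(triethylsilyl)oxy]octahydronaphthalen-1(2H)-one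
Product: 14 junenol [(1S,2S,4aR,8aS)-4a-methyl-8-methylidene-2-(propan-2-yl)decahydronaphthalen-1-ol], via junenol triethylsilyl ether 13 (not isolated)
Conditions: Ph3PCH3Br (4 equiv), KOtBu (3.8 equiv), toluene, 0 → 80 °C; then Bu4NF, THF, rt
Reagents that add atoms: methyltriphenylphosphonium bromide, C[P+](c1ccccc1)(c1ccccc1)c1ccccc1.[Br-]
Why: Wittig methylenation with the salt-free ylide turns the C4 carbonyl into C4=C15; a slight deficit of KOtBu avoids free alkoxide. The equatorial C6–O bond is poorly aligned with a C4–C5 enolate, so β-elimination is not expected, and the trans fusion should be the more stable arrangement at C5. Fluoride then cleaves the triethylsilyl ether in the same flask.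

Step 8
Reactants: 15 p-coumaric acid [(2E)-3-(4-hydroxyphenyl)prop-2-enoic acid]
Product: 17 (2E)-3-{4-[(tert-butyldimethylsilyl)oxy]phenyl}prop-2-enoic acid, via bis-silylated coumarate 16 (not isolated)
Conditions: TBSCl (2.3 equiv), imidazole, DMF, rt; then AcOH, THF–H2O, rt
Reagents that add atoms: tert-butylchlorodimethylsilane, CC(C)(C)[Si](C)(C)Cl
Why: Silylation of both the phenol and the acid is followed by selective hydrolysis of the labile silyl ester. The aryl silyl ether survives mild aqueous acid and the (E)-alkene is not touched.

Step 9
Reactants: 17 (2E)-3-{4-[(tert-butyldimethylsilyl)oxy]phenyl}prop-2-enoic acid; 14 junenol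
Product: 19 (1S,2S,4aR,8aS)-4a-methyl-8-methylidene-2-(propan-2-yl)decahydronaphthalen-1-yl (2E)-3-{4-[(tert-butyldimethylsilyl)oxy]phenyl}prop-2-enoate, via mixed anhydride 18 (not isolated)
Conditions: 2,4,6-Cl3C6H2COCl, Et3N, toluene, rt; then 14, DMAP, toluene, rt → 50 °C
Reagents that add atoms: none
Why: Yamaguchi esterification: DMAP attacks the less hindered cinnamoyl carbonyl of 18 and the acylpyridinium ion acylates the crowded equatorial C6 hydroxyl with retention at C6. The conditions are not acidic, so C4=C15 stays exocyclic and the (E)-alkene is kept.

Step 10
Reactants: 19 (1S,2S,4aR,8aS)-4a-methyl-8-methylidene-2-(propan-2-yl)decahydronaphthalen-1-yl (2E)-3-{4-[(tert-butyldimethylsilyl)oxy]phenyl}prop-2-enoate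
Product: 20 (1S,2S,4aR,8aS)-4a-methyl-8-methylidene-2-(propan-2-yl)decahydronaphthalen-1-yl (2E)-3-(4-hydroxyphenyl)prop-2-enoate (CNP0321375.1)
Conditions: Bu4NF, AcOH, THF, 0 °C
Reagents that add atoms: none
Why: Fluoride cleaves the aryl silyl ether. The AcOH buffer protonates the phenoxide at once, so the hindered ester and the exocyclic alkene should not be affected.

## Compound list

1 | 3-ethoxycyclohex-2-en-1-one | CCOC1=CC(=O)CCC1 | starting material
2 | allylmagnesium bromide | C=CC[Mg]Br | starting material
3 | 3-ethoxy-1-(prop-2-en-1-yl)cyclohex-2-en-1-ol (racemic, not isolated) | C=CCC1(O)C=C(OCC)CCC1 | intermediate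
4 | 3-(prop-2-en-1-yl)cyclohex-2-en-1-one | C=CCC1=CC(=O)CCC1 | intermediate
5 | 3-methylbutanal | CC(C)CC=O | starting material
6 | 3-methyl-2-methylidenebutanal (2-isopropylacrolein) | C=C(C=O)C(C)C | intermediate
7 | trimethylaluminium | C[Al](C)C | starting material
8 | dimethyl{[(3R)-3-methyl-3-(prop-2-en-1-yl)cyclohex-1-en-1-yl]oxy}alumane (not isolated) | C=CC[C@@]1(C)CCCC(O[Al](C)C)=C1 | intermediate
9 | (2S,3R)-2-[(1R)-1-hydroxy-3-methyl-2-methylidenebutyl]-3-methyl-3-(prop-2-en-1-yl)cyclohexan-1-one | C=CC[C@@]1(C)CCCC(=O)[C@@H]1[C@@H](O)C(=C)C(C)C | intermediate
10 | (4aR,8R,8aS)-8-hydroxy-4a-methyl-7-(propan-2-yl)-3,4,4a,5,8,8a-hexahydronaphthalen-1(2H)-one | O=C1CCC[C@]2(C)CC=C(C(C)C)[C@H](O)[C@@H]12 | intermediate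
11 | (4aR,7S,8S,8aS)-8-hydroxy-4a-methyl-7-(propan-2-yl)octahydronaphthalen-1(2H)-one | O=C1CCC[C@]2(C)CC[C@@H](C(C)C)[C@H](O)[C@@H]12 | intermediate
12 | (4aR,7S,8S,8aS)-4a-methyl-7-(propan-2-yl)-8-[(triethylsilyl)oxy]octahydronaphthalen-1(2H)-one | O=C1CCC[C@]2(C)CC[C@@H](C(C)C)[C@H](O[Si](CC)(CC)CC)[C@@H]12 | intermediate
13 | triethyl{[(1S,2S,4aR,8aS)-4a-methyl-8-methylidene-2-(propan-2-yl)decahydronaphthalen-1-yl]oxy}silane (not isolated) | C=C1CCC[C@]2(C)CC[C@@H](C(C)C)[C@H](O[Si](CC)(CC)CC)[C@@H]12 | intermediate
14 | junenol, (1S,2S,4aR,8aS)-4a-methyl-8-methylidene-2-(propan-2-yl)decahydronaphthalen-1-ol | C=C1CCC[C@]2(C)CC[C@@H](C(C)C)[C@H](O)[C@@H]12 | intermediate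
15 | p-coumaric acid, (2E)-3-(4-hydroxyphenyl)prop-2-enoic acid | O=C(O)/C=C/c1ccc(O)cc1 | starting material
16 | tert-butyldimethylsilyl (2E)-3-{4-[(tert-butyldimethylsilyl)oxy]phenyl}prop-2-enoate (not isolated) | CC(C)(C)[Si](C)(C)OC(=O)/C=C/c1ccc(O[Si](C)(C)C(C)(C)C)cc1 | intermediate
17 | (2E)-3-{4-[(tert-butyldimethylsilyl)oxy]phenyl}prop-2-enoic acid | O=C(O)/C=C/c1ccc(O[Si](C)(C)C(C)(C)C)cc1 | intermediate
18 | (2E)-3-{4-[(tert-butyldimethylsilyl)oxy]phenyl}prop-2-enoic 2,4,6-trichlorobenzoic anhydride (not isolated) | O=C(/C=C/c1ccc(O[Si](C)(C)C(C)(C)C)cc1)OC(=O)c1c(Cl)cc(Cl)cc1Cl | intermediate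
19 | (1S,2S,4aR,8aS)-4a-methyl-8-methylidene-2-(propan-2-yl)decahydronaphthalen-1-yl (2E)-3-{4-[(tert-butyldimethylsilyl)oxy]phenyl}prop-2-enoate | C=C1CCC[C@]2(C)CC[C@@H](C(C)C)[C@H](OC(=O)/C=C/c3ccc(O[Si](C)(C)C(C)(C)C)cc3)[C@@H]12 | intermediate
20 | (1S,2S,4aR,8aS)-4a-methyl-8-methylidene-2-(propan-2-yl)decahydronaphthalen-1-yl (2E)-3-(4-hydroxyphenyl)prop-2-enoate | C=C1CCC[C@]2(C)CC[C@@H](C(C)C)[C@H](OC(=O)/C=C/c3ccc(O)cc3)[C@@H]12 | target

## Step count and least certain steps

Total step count: 10. Longest linear sequence: 8 steps (steps 1, 3, 4, 5, 6, 7, 9, 10, from 1 to 20).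

Step 3 (key step).
- What may go wrong: incomplete facial discrimination at C5 between the methyl and allyl flanks of C10 during the aldol. Slow trapping at the hindered enolate carbon would also let methyl transfer from residual 7 to 6, and retro-aldol on warming, compete. Erosion of enantioselectivity at C10 is a lesser risk.
- Fallback: control of C5, C6 and C7 is moved from kinetic to thermodynamic. It sets out from 9 obtained in admixture with its C5,C6-bis-epimer, the syn-to-allyl aldol adduct F1. Steps 4 and 5 are run on the mixture. F1 then gives the cis-fused hydroxy enone F2 and, by the same hydroxyl-directed hydrogenation, the tris-epimeric ketol F3, which differs from 11 at C5, C6 and C7 but not at C10. Brief treatment of the mixture with K2CO3 in MeOH at room temperature opens F3 by retro-aldol cleavage of C5–C6 to the ring-opened keto aldehyde F4. In F4 both C7 (α to the aldehyde) and C5 (α to the ketone) equilibrate. Intramolecular aldol re-closure should funnel the material into the trans-fused, all-equatorial ketol, so the fallback comes back to the route at 11. The equatorial hydroxyl of 11 is poorly aligned for E1cB dehydration; a short reaction time at low temperature should hold the equilibration at the ketol stage.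

Step 4.
- What may go wrong: slow closure onto the hindered 1,1-disubstituted alkene. Intermolecular metathesis at the allyl terminus, ruthenium hydride-mediated migration of the allyl double bond or of the allylic alcohol, and thermal retro-aldol of the free ketol could then compete.
- Fallback: the carbinol is masked before ring closure, and C7 is then set by the steric bias of the bicycle instead of by the hydroxyl. It sets out from 9. TESCl, imidazole, DMF gives the triethylsilyl ether F5, which can be heated with the same ruthenium catalyst in toluene at 80 °C without retro-aldol to give the bicyclic silyl ether F6. Hydrogenation over Pd/C in EtOAc from the α face, away from the axial C14 methyl, then gives 12, where the fallback comes back to the route (steps 5 and 6 are not needed).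

Step 7.
- What may go wrong: proton transfer from C5 or C3 to the ylide in place of addition to the crowded C4 carbonyl. This would cause incomplete conversion, epimerisation at C5 or β-elimination of the silyloxy group.
- Fallback: a two-stage Peterson olefination with a non-basic organocerium nucleophile. It sets out from 12. Me3SiCH2Li/CeCl3 in THF at −78 °C adds to the ketone to give the β-hydroxysilane F7; the configuration at the new carbinol is immaterial. HF·pyridine in THF then brings about the elimination to C4=C15 and removes the triethylsilyl group in the same operation, so the fallback comes back to the route at 14.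

Step 9.
- What may go wrong: slow acyl transfer to the C6 hydroxyl, which is flanked by the C4 methylidene and the C7 isopropyl group. The mixed anhydride would then be diverted to the symmetric anhydride or the trichlorobenzoate.
- Fallback: the cinnamate is built on the alcohol from a small acyl unit. It sets out from 14. Heating with Meldrum's acid (2,2-dimethyl-1,3-dioxane-4,6-dione) in toluene at 100 °C transfers a malonyl group through the unhindered acylketene and gives the malonate half-ester F8. Knoevenagel–Doebner condensation of F8 with 4-hydroxybenzaldehyde (pyridine, cat. piperidine, 50 °C), with loss of CO2, then gives the (E)-p-coumarate directly without phenol protection. The fallback comes back to the route at 20 (steps 8 and 10 are not needed).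

## Further compounds

F1 | step 3 | (2R,3R)-2-[(1S)-1-hydroxy-3-methyl-2-methylidenebutyl]-3-methyl-3-(prop-2-en-1-yl)cyclohexan-1-one | C=CC[C@@]1(C)CCCC(=O)[C@H]1[C@H](O)C(=C)C(C)C
F2 | step 3 | (4aR,8S,8aR)-8-hydroxy-4a-methyl-7-(propan-2-yl)-3,4,4a,5,8,8a-hexahydronaphthalen-1(2H)-one | O=C1CCC[C@]2(C)CC=C(C(C)C)[C@@H](O)[C@H]12
F3 | step 3 | (4aR,7R,8R,8aR)-8-hydroxy-4a-methyl-7-(propan-2-yl)octahydronaphthalen-1(2H)-one | O=C1CCC[C@]2(C)CC[C@H](C(C)C)[C@@H](O)[C@H]12
F4 | step 3 | 3-methyl-2-{2-[(1R)-1-methyl-3-oxocyclohexyl]ethyl}butanal (C2 epimers) | O=CC(C(C)C)CC[C@@]1(C)CCCC(=O)C1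
F5 | step 4 | (2S,3R)-3-methyl-2-{(1R)-3-methyl-2-methylidene-1-[(triethylsilyl)oxy]butyl}-3-(prop-2-en-1-yl)cyclohexan-1-one | C=CC[C@@]1(C)CCCC(=O)[C@@H]1[C@@H](O[Si](CC)(CC)CC)C(=C)C(C)C
F6 | step 4 | (4aR,8R,8aS)-4a-methyl-7-(propan-2-yl)-8-[(triethylsilyl)oxy]-3,4,4a,5,8,8a-hexahydronaphthalen-1(2H)-one | O=C1CCC[C@]2(C)CC=C(C(C)C)[C@H](O[Si](CC)(CC)CC)[C@@H]12
F7 | step 7 | (4aR,7S,8S,8aS)-4a-methyl-7-(propan-2-yl)-8-[(triethylsilyl)oxy]-1-[(trimethylsilyl)methyl]decahydronaphthalen-1-ol (configuration at C1 not controlled) | C[Si](C)(C)CC1(O)CCC[C@]2(C)CC[C@@H](C(C)C)[C@H](O[Si](CC)(CC)CC)[C@@H]12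
F8 | step 9 | 3-{[(1S,2S,4aR,8aS)-4a-methyl-8-methylidene-2-(propan-2-yl)decahydronaphthalen-1-yl]oxy}-3-oxopropanoic acid | C=C1CCC[C@]2(C)CC[C@@H](C(C)C)[C@H](OC(=O)CC(=O)O)[C@@H]12
A1 | alternative 1 | [(1E,5S,6S,7Z)-6,8-bis(tert-butyldimethylsilyloxy)-2-methyl-5-(propan-2-yl)deca-1,7,9-trien-1-yl]sulfonylbenzene | C=C/C(O[Si](C)(C)C(C)(C)C)=C/[C@@H](O[Si](C)(C)C(C)(C)C)[C@H](C(C)C)CC/C(C)=C/S(=O)(=O)c1ccccc1
A2 | alternative 1 | trans-fused Diels–Alder adduct, 4,6-bis(tert-butyldimethylsilyloxy)-1-(phenylsulfonyl)eudesm-3-ene (eudesmane numbering) | CC(C)(C)[Si](C)(C)OC1=CC[C@@H](S(=O)(=O)c3ccccc3)[C@]2(C)CC[C@@H](C(C)C)[C@H](O[Si](C)(C)C(C)(C)C)[C@@H]12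
A3 | alternative 2 | thymoquinone, 2-methyl-5-(propan-2-yl)cyclohexa-2,5-diene-1,4-dione | CC1=CC(=O)C(C(C)C)=CC1=O
A4 | alternative 2 | (E)-1-(tert-butyldimethylsilyloxy)buta-1,3-diene | C=C/C=C/O[Si](C)(C)C(C)(C)C
A5 | alternative 2 | cis-fused Diels–Alder adduct, 4-(tert-butyldimethylsilyloxy)eudesma-2,7-diene-6,9-dione (eudesmane numbering) | CC(C)(C)[Si](C)(C)O[C@@H]1C=CC[C@]2(C)C(=O)C=C(C(C)C)C(=O)[C@H]12
A6 | alternative 3 | (2E,6E)-farnesyl diphosphate | CC(C)=CCC/C(C)=C/CC/C(C)=C/COP(=O)(O)OP(=O)(O)O
A7 | alternative 3 | junenol (identical with 14) | C=C1CCC[C@]2(C)CC[C@@H](C(C)C)[C@H](O)[C@@H]12
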